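**Numbering.** Compounds 1–13 are fixed by the steps below and used throughout; 13 is the target, 7 and 8 are the substrates of the key step and 9 is its product.

## Analysis of the target

Compound 13 is an isoflavone, a chromen-4-one in which ring A (C4a to C8a) carries hydroxyls at C5 and C7, ring C (O1, C2, C3, C4, C4a, C8a) holds the carbonyl at C4, and ring B is attached at C3. Ring B has a free hydroxyl at C3', a methoxy group at C4' and an (E)-3-methylbuta-1,3-dienyl chain at C5'. The methyl ether therefore sits on the oxygen para to C1' and the free phenol on a meta oxygen. There is no stereocenter; the only stereochemical element is the E double bond of the diene. The diene is the fragile part of the molecule (protic and Lewis acids, hydrogenation, radicals and dienophiles all attack it). The three phenols are acidic and oxidisable, and C2 of the chromone is open to hydroxide. The difficulty lies in closing ring C regioselectively between two electron-rich arenes, in getting the oxygen pattern of ring B right, and in placing the diene so late that no acid or reductant follows it. The plan turns on C4. It is a bare carbonyl carbon whose two neighbours are C3, the nucleophilic carbon of an aryl enol ether O1–C2=C3 once ring C is opened, and C4a, one of two identical C–H positions ortho to the ether oxygen of a symmetric 3,5-dioxygenated ring A. C4 can therefore be brought in as carbon monoxide and inserted between two C–H bonds.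

## Retrosynthetic reasoning

**13 to 10 and 12.** The bond between C5' and the first carbon of the diene is cut first, so that the diene enters in the last step by a Suzuki–Miyaura coupling under mild base. The whole five-carbon unit arrives with its E geometry already fixed in boronate 12. The handle on ring B is a chloride and not a bromide, because it has to pass through a palladium/CO step without undergoing oxidative addition. The price is that the forward coupling must activate an electron-rich aryl chloride in the presence of three free phenols.

**12 to 11.** The C–B bond is cut. A syn, anti-Markovnikov hydroboration of the terminal alkyne of enyne 11 sets the E geometry and leaves the 1,1-disubstituted alkene alone.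

**10 to 9.** The three benzyl ethers are removed before the diene exists. The dependable debenzylations (Lewis acid or hydrogenolysis) would both destroy a diene. A Lewis-acid cleavage is preferred over hydrogenolysis so that the C–Cl bond and the C2=C3 bond of 9 survive.

**9 to 7 and 8.** This is the key disconnection: C3–C4 and C4–C4a are cut, C4 leaves as carbon monoxide 8, and ring C opens to the aryl styryl ether 7. Cutting here means that neither ring A nor C3 needs a halogen, an acyl group or a carboxyl group beforehand. The symmetry of ring A in 7 removes the regiochemical question at C4a. The forward reaction has to palladate C3, insert 8, and acylate ring A ortho to the ether oxygen. In 9 ring B and O1 are trans across C2=C3, because C4 and O1 are both in the ring. The C3–H bond that is replaced must therefore lie cis to the aryloxy oxygen, and that is the E configuration of 7. The Z geometry would require the double bond to invert during the reaction, so 7 is planned as the E isomer.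

**7 to 5 and 6.** The O1–C2 bond is cut to give phenol 6 and the (E)-vinyl iodide 5. A copper-catalysed Ullmann-type O-vinylation retains the alkene geometry, so the E configuration needed for the key step is carried over from 5. The shorter base-mediated addition of 6 to a terminal arylalkyne is set aside, since anti addition delivers the Z geometry as the kinetic product.

**5 to 4.** The C2=C3 double bond is cut by a one-carbon Takai iodo-olefination of aldehyde 4, which gives the E vinyl iodide directly.

**4 to 3 to 2 to 1.** The oxygen pattern of ring B is set here. Benzylating the free phenol of 1 directly would put the benzyl group on the oxygen para to the formyl group and leave the methyl on the meta oxygen, the reverse of what 13 needs. So 1 is first demethylated to catechol 2. The more acidic hydroxyl of 2 (para to the formyl group, ortho to chlorine) is methylated to give 3, and the remaining meta hydroxyl is benzylated to give 4.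

## Alternatives that were turned down

**Alternative 1:** Ring C is cut at C4–C3 and O1–C2. Ring A comes as the benzodioxinone A1, which already carries C4 as a masked salicylate carbonyl, and ring B comes as the β-methoxystyrene A2. In the forward step, irradiation of A1 expels the ketone of the acetonide and releases the quinoketene A3. The aryl-bearing carbon of A2 attacks the ketene carbon, the ring oxygen closes on the oxocarbenium carbon, and loss of the alcohol from C2 gives the protected bromo isoflavone A4.
- For: polarity fixes the regiochemistry (aryl at C3) without ambiguity. No transition metal is present, so a bromide can be carried and the final coupling is easier than with the chloride of 10. Either geometry of A2 converges, which is a real advantage over the chosen route, where 7 must be E.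
- Against: quinoketenes are trapped well by heteroatom nucleophiles and strongly polarised π-systems, whereas A2 is a mono-oxygenated styrene weakened further by bromine. Dimerisation of A3 or its return to A1 may therefore win. The aryl bromide is itself photolabile at the wavelengths that open A1. Ring A has to be carboxylated and ketalised first, and the methoxymethyl groups need an acidic removal.
- Comparison: the key step is as speculative as the chosen one and the step count is similar. The chosen route takes C4 from 8 instead of a pre-installed carboxyl group and uses phenol 6 as bought.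

**Alternative 2:** The C3–C1' bond is made by migration. The precursor is the 2'-hydroxychalcone A5, assembled by an aldol condensation. A stoichiometric oxidant of trivalent thallium in methanol moves ring B from C2 to C3 and gives the dimethyl acetal A6. Acid in the same pot closes O1–C2 and frees the phenols to give the bromo triphenol A7.
- For: this is the established laboratory route to isoflavones and follows the biosynthesis. It is short, and it ends directly at a free triphenol aryl bromide that couples more readily than chloride 10. On precedent it is clearly stronger than the chosen strategy, and on step count at least equal.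
- Against: it consumes a full equivalent of a highly toxic thallium salt. The migrating ring B carries a halogen, and its para methoxy group is flanked by two ortho substituents and twisted out of conjugation, which lowers the migratory aptitude. The free 2'-hydroxyl can divert the oxidation towards five-ring or flavone-type products.
- Comparison: the chosen strategy offers a catalytic ring closure from two partners that are unfunctionalised at the reacting carbons, with no stoichiometric heavy-metal oxidant. The chemistry of this alternative is kept in reserve as the fallback for step 6.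

**Alternative 3:** Ring C is cut at O1–C8a and C4–C4a. Ring A comes as the aryne A9, released by fluoride from the silyl triflate A8. C2, C3, C4 and ring B come as the formyl ester A10. The enolate oxygen of A10 adds to the aryne carbon remote from the 3-benzyloxy group (the future C8a). The aryl anion formed at C4a, stabilised by the adjacent benzyloxy group, attacks the ester and closes ring C to give the bromo isoflavone A11.
- For: the regiochemistry of addition to a 3-alkoxyaryne is well understood and matches the 5,7-pattern. The conditions are mild and metal-free, so a bromide is tolerated. A11 is the bromo analogue of 9 and would couple more easily at the end.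
- Against: A8 needs several steps from 6 (ortho halogenation, silyl transfer, triflation) and A10 needs a homologation and a formylation from aldehyde 4. Stabilised 1,3-dicarbonyl enolates normally attack arynes through carbon and then insert the aryne into a C–C bond, so the required O-arylation is not the expected course.
- Comparison: it has more steps and a doubtful chemoselectivity in the key step. The chosen route uses 6 directly and forms the same ring from C–H bonds.

Key step: step 6

Remark on the chemistry: ring B and O1 are trans across C2=C3 in 9, so the carbonylation substrate 7 is made as the E enol ether; the methyl/benzyl pattern of ring B is set by methylating the oxygen para to the formyl group before benzylating the meta oxygen.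

## Route

Step 1
Reactants: 1 5-chlorovanillin (3-chloro-4-hydroxy-5-methoxybenzaldehyde)
Product: 2 3-chloro-4,5-dihydroxybenzaldehyde
Conditions: AlCl3, pyridine, CH2Cl2, reflux; then aq. HCl
Reagents that add atoms: none
Why: O-demethylation of an ortho-hydroxyaryl methyl ether; AlCl3 is held as a chelate by the free phenol and the neighbouring methoxy oxygen, and pyridine removes the activated methyl group by SN2 attack, so the aldehyde and the chloride are not touched.

Step 2
Reactants: 2 3-chloro-4,5-dihydroxybenzaldehyde
Product: 3 3-chloro-5-hydroxy-4-methoxybenzaldehyde
Conditions: MeI (1.2 equiv), Li2CO3 (1.2 equiv), DMF, 40 °C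
Reagents that add atoms: iodomethane, CI
Why: regioselective Williamson etherification; the hydroxyl para to the formyl group and ortho to chlorine is much the more acidic, so a weak base forms only that phenoxide and methylation should occur there, leaving the meta hydroxyl free.

Step 3
Reactants: 3 3-chloro-5-hydroxy-4-methoxybenzaldehyde
Product: 4 3-(benzyloxy)-5-chloro-4-methoxybenzaldehyde
Conditions: BnBr, K2CO3, DMF, rt
Reagents that add atoms: benzyl bromide, BrCc1ccccc1
Why: Williamson etherification of the only remaining phenol; the benzyl group masks it through the organometallic steps and is later removed together with those of ring A.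

Step 4
Reactants: 4 3-(benzyloxy)-5-chloro-4-methoxybenzaldehyde
Product: 5 (E)-1-(benzyloxy)-3-chloro-5-(2-iodovinyl)-2-methoxybenzene
Conditions: CHI3, CrCl2, THF, 0 °C to rt
Reagents that add atoms: iodoform, IC(I)I
Why: Takai olefination; the geminal dichromium species formed from CHI3 and divalent chromium adds to the aldehyde and eliminates with the aryl group and iodine anti, which should give the E vinyl iodide, while the aryl chloride and the benzyl ether are inert to CrCl2.

Step 5
Reactants: 5 (E)-1-(benzyloxy)-3-chloro-5-(2-iodovinyl)-2-methoxybenzene; 6 3,5-bis(benzyloxy)phenol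
Product: 7 (E)-1,3-bis(benzyloxy)-5-{2-[3-(benzyloxy)-5-chloro-4-methoxyphenyl]vinyloxy}benzene
Conditions: CuI (10 mol%), N,N-dimethylglycine hydrochloride (30 mol%), Cs2CO3, 1,4-dioxane, 70 °C
Reagents that add atoms: none
Why: Ullmann-type copper-catalysed C–O coupling of a vinyl iodide with a phenol, which proceeds with retention of the alkene geometry; the vinyl iodide reacts far faster than the aryl chloride, and the E iodide cannot lose HI by anti elimination.

Step 6
Reactants: 7 (E)-1,3-bis(benzyloxy)-5-{2-[3-(benzyloxy)-5-chloro-4-methoxyphenyl]vinyloxy}benzene; 8 carbon monoxide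
Product: 9 5,7-bis(benzyloxy)-3-[3-(benzyloxy)-5-chloro-4-methoxyphenyl]-4H-chromen-4-one
Conditions: Pd(OAc)2 (10 mol%), Cu(OAc)2 (2.5 equiv), KOPiv (0.5 equiv), CO (5 bar), toluene/DMSO (9:1), 4 Å MS, 90 °C
Reagents that add atoms: carbon monoxide (8), [C-]#[O+]
Why: Proposed new method: electrophilic Pd(OAc)2 is expected to attack the E enol ether 7 at C3, its most nucleophilic carbon, and acetate or pivalate then removes the C3 proton that lies cis to the aryloxy oxygen, leaving a vinyl complex of divalent palladium with the metal on the side of ring A. Under 5 bar of CO, insertion into the C3–Pd bond should be faster than any other step and gives an acylpalladium species, which metalates one of the two equivalent C–H positions of ring A ortho to the ether oxygen, each activated by an ortho and a para benzyloxy group. Reductive elimination from the resulting seven-membered palladacycle (Pd, C4, C3, C2, O1, C8a, C4a) forms C4–C4a and closes the six-membered ring C, so the closure is an intramolecular C–H acylation of ring A, with C3–C4 made in the insertion and C4 supplied by CO. Zerovalent palladium is returned to divalent palladium by two equivalents of Cu(OAc)2. The closest known reaction type is the Pd(OAc)2-catalysed oxidative double C–H carbonylation of diaryl ethers to xanthones; replacing one of the arenes by the vinylic C–H bond of an aryl enol ether has not been shown. No stereocenter is formed. The step needs CO insertion to precede C–C bond formation (direct C3–C4a coupling would close a five-membered furan ring), which CO pressure should secure; it needs acylation at C4a, which the symmetry of ring A and the tether secure, since the third C–H between the two benzyloxy groups is out of reach; and it needs an intact C–Cl bond, which the absence of phosphine ligands secures. KOPiv and molecular sieves keep the medium dry and near neutral so that the acetic acid set free does not hydrolyse the enol ether.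

Step 7
Reactants: 9 5,7-bis(benzyloxy)-3-[3-(benzyloxy)-5-chloro-4-methoxyphenyl]-4H-chromen-4-one
Product: 10 3-(3-chloro-5-hydroxy-4-methoxyphenyl)-5,7-dihydroxy-4H-chromen-4-one
Conditions: BCl3, C6HMe5 (pentamethylbenzene), CH2Cl2, −78 °C; then MeOH
Reagents that add atoms: none
Why: Lewis-acid cleavage of aryl benzyl ethers with a non-Lewis-basic cation scavenger; pentamethylbenzene captures the benzyl cations before they can alkylate the electron-rich ring A, and at −78 °C the methyl ether, the C–Cl bond and the C2=C3 bond should remain.

Step 8
Reactants: 11 2-methylbut-1-en-3-yne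
Product: 12 (E)-4,4,5,5-tetramethyl-2-(3-methylbuta-1,3-dien-1-yl)-1,3,2-dioxaborolane
Conditions: HBpin, Cp2Zr(H)Cl (5 mol%), CH2Cl2, rt, sealed vessel
Reagents that add atoms: pinacolborane (4,4,5,5-tetramethyl-1,3,2-dioxaborolane), CC1(C)OBOC1(C)C
Why: zirconium-catalysed hydroboration of a terminal alkyne; syn, anti-Markovnikov addition of the Zr–H bond followed by transfer to boron gives the E alkenylboronate, and the alkyne reacts well before the 1,1-disubstituted alkene.

Step 9
Reactants: 10 3-(3-chloro-5-hydroxy-4-methoxyphenyl)-5,7-dihydroxy-4H-chromen-4-one; 12 (E)-4,4,5,5-tetramethyl-2-(3-methylbuta-1,3-dien-1-yl)-1,3,2-dioxaborolane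
Product: 13 5,7-dihydroxy-3-{3-hydroxy-4-methoxy-5-[(E)-3-methylbuta-1,3-dien-1-yl]phenyl}-4H-chromen-4-one
Conditions: Pd(OAc)2 (5 mol%), SPhos (10 mol%), K3PO4, 1,4-dioxane/H2O (4:1), 80 °C, degassed; then aq. NH4Cl
Reagents that add atoms: none
Why: Suzuki–Miyaura coupling; the electron-rich biaryl phosphine SPhos enables oxidative addition into the aryl chloride in the presence of free phenols, transmetalation and reductive elimination retain the E geometry of 12, and the phenoxide form of the chromone should resist ring opening by base.

## Compound list

1 | 5-chlorovanillin (3-chloro-4-hydroxy-5-methoxybenzaldehyde) | COc1cc(C=O)cc(Cl)c1O | starting material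
2 | 3-chloro-4,5-dihydroxybenzaldehyde | O=Cc1cc(O)c(O)c(Cl)c1 | intermediate
3 | 3-chloro-5-hydroxy-4-methoxybenzaldehyde | COc1c(O)cc(C=O)cc1Cl | intermediate
4 | 3-(benzyloxy)-5-chloro-4-methoxybenzaldehyde | COc1c(Cl)cc(C=O)cc1OCc1ccccc1 | intermediate
5 | (E)-1-(benzyloxy)-3-chloro-5-(2-iodovinyl)-2-methoxybenzene | COc1c(Cl)cc(/C=C/I)cc1OCc1ccccc1 | intermediate
6 | 3,5-bis(benzyloxy)phenol | Oc1cc(OCc2ccccc2)cc(OCc2ccccc2)c1 | starting material
7 | (E)-1,3-bis(benzyloxy)-5-{2-[3-(benzyloxy)-5-chloro-4-methoxyphenyl]vinyloxy}benzene | COc1c(Cl)cc(/C=C/Oc2cc(OCc3ccccc3)cc(OCc3ccccc3)c2)cc1OCc1ccccc1 | intermediate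
8 | carbon monoxide | [C-]#[O+] | starting material
9 | 5,7-bis(benzyloxy)-3-[3-(benzyloxy)-5-chloro-4-methoxyphenyl]-4H-chromen-4-one | O=c1c(-c2cc(Cl)c(OC)c(OCc3ccccc3)c2)coc2cc(OCc3ccccc3)cc(OCc3ccccc3)c12 | intermediate
10 | 3-(3-chloro-5-hydroxy-4-methoxyphenyl)-5,7-dihydroxy-4H-chromen-4-one | O=c1c(-c2cc(Cl)c(OC)c(O)c2)coc2cc(O)cc(O)c12 | intermediate
11 | 2-methylbut-1-en-3-yne | C=C(C)C#C | starting material
12 | (E)-4,4,5,5-tetramethyl-2-(3-methylbuta-1,3-dien-1-yl)-1,3,2-dioxaborolane | C=C(C)/C=C/B1OC(C)(C)C(C)(C)O1 | intermediate
13 | 5,7-dihydroxy-3-{3-hydroxy-4-methoxy-5-[(E)-3-methylbuta-1,3-dien-1-yl]phenyl}-4H-chromen-4-one | C=C(C)/C=C/c1cc(-c2coc3cc(O)cc(O)c3c2=O)cc(O)c1OC | target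

## Step count and risks

Total step count: 9. Longest linear sequence: 8 (steps 1 to 7 and 9); step 8 is a one-step side branch.

**Step 6 (key step, proposed new method).**
- What may go wrong: C3 and C4a may couple before CO is taken up, closing a five-membered ring. The enol ether may be hydrolysed or acetoxylated by the acetic acid set free. CO may reduce the catalyst to inactive metal faster than C–H palladation occurs. Ring A may be palladated at the unproductive position between its two benzyloxy groups.
- Fallback (known chemistry): it sets out from aldehyde 4 and returns to the route at 9. A Claisen–Schmidt condensation of 4 with 1-[2,4-bis(benzyloxy)-6-hydroxyphenyl]ethan-1-one F1 (KOH, EtOH, rt) should give the chalcone (E)-1-[2,4-bis(benzyloxy)-6-hydroxyphenyl]-3-[3-(benzyloxy)-5-chloro-4-methoxyphenyl]prop-2-en-1-one F2. Oxidative 1,2-aryl migration with Tl(NO3)3 in MeOH/HC(OMe)3 should give 1-[2,4-bis(benzyloxy)-6-hydroxyphenyl]-2-[3-(benzyloxy)-5-chloro-4-methoxyphenyl]-3,3-dimethoxypropan-1-one F3. Dilute HCl in MeOH at 50 °C should then close ring C with loss of methanol to give 9.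

**Step 9.**
- What may go wrong: oxidative addition into the aryl chloride may be slow once the substrate is a poorly soluble polyphenoxide. Protodeboronation or thermal oligomerisation of the dienylboronate may then outrun the coupling, and prolonged heating in aqueous base may open the pyranone ring.
- Fallback: it sets out from 10 and returns at 13. Acetylation (Ac2O, pyridine) should give 3-[3-(acetyloxy)-5-chloro-4-methoxyphenyl]-4-oxo-4H-chromene-5,7-diyl diacetate F4. Coupling of this neutral, soluble chloride with 12 under anhydrous conditions (Pd(OAc)2, SPhos, K3PO4, toluene, 90 °C) should give 3-{3-(acetyloxy)-4-methoxy-5-[(E)-3-methylbuta-1,3-dien-1-yl]phenyl}-4-oxo-4H-chromene-5,7-diyl diacetate F5. Methanolysis (K2CO3, MeOH, 0 °C to rt), which the diene tolerates, should give 13.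

**Step 5.**
- What may go wrong: base-induced loss of HI from any Z iodide carried over from step 4, erosion of the alkene geometry at copper, or slow coupling of the electron-rich phenol, any of which lowers the amount of E ether that the key step needs.
- Fallback: it sets out from aldehyde 4 and returns at 7, replacing steps 4 and 5. Ohira–Bestmann homologation (dimethyl (1-diazo-2-oxopropyl)phosphonate, K2CO3, MeOH) should give 1-(benzyloxy)-3-chloro-5-ethynyl-2-methoxybenzene F6. Hydroboration (HBpin, Cp2Zr(H)Cl cat.) should give (E)-2-{2-[3-(benzyloxy)-5-chloro-4-methoxyphenyl]vinyl}-4,4,5,5-tetramethyl-1,3,2-dioxaborolane F7. A Chan–Lam coupling of F7 with 6 (Cu(OAc)2, pyridine, 4 Å MS, CH2Cl2, air, rt) should give 7 with the E geometry fixed by the syn hydroboration.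

**Step 2.**
- What may go wrong: methylation of both oxygens, or of the meta oxygen, if the two phenoxides equilibrate under the reaction conditions. That would lead back to the wrong ring B pattern.
- Fallback: it sets out from 2 and returns at 4, replacing steps 2 and 3 and using the opposite selectivity principle. In the dianion of 2 (NaH, 2.2 equiv, DMSO) the meta phenoxide is the more nucleophilic, so one equivalent of BnBr should give 3-(benzyloxy)-5-chloro-4-hydroxybenzaldehyde F8. Methylation of the remaining para hydroxyl (MeI, K2CO3, DMF) should give 4.

## Further compounds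

F1 | step 6 | 1-[2,4-bis(benzyloxy)-6-hydroxyphenyl]ethan-1-one | CC(=O)c1c(O)cc(OCc2ccccc2)cc1OCc1ccccc1
F2 | step 6 | (E)-1-[2,4-bis(benzyloxy)-6-hydroxyphenyl]-3-[3-(benzyloxy)-5-chloro-4-methoxyphenyl]prop-2-en-1-one | COc1c(Cl)cc(/C=C/C(=O)c2c(O)cc(OCc3ccccc3)cc2OCc2ccccc2)cc1OCc1ccccc1
F3 | step 6 | 1-[2,4-bis(benzyloxy)-6-hydroxyphenyl]-2-[3-(benzyloxy)-5-chloro-4-methoxyphenyl]-3,3-dimethoxypropan-1-one (racemic) | COc1c(Cl)cc(C(C(OC)OC)C(=O)c2c(O)cc(OCc3ccccc3)cc2OCc2ccccc2)cc1OCc1ccccc1
F4 | step 9 | 3-[3-(acetyloxy)-5-chloro-4-methoxyphenyl]-4-oxo-4H-chromene-5,7-diyl diacetate | COc1c(Cl)cc(-c2coc3cc(OC(C)=O)cc(OC(C)=O)c3c2=O)cc1OC(C)=O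
F5 | step 9 | 3-{3-(acetyloxy)-4-methoxy-5-[(E)-3-methylbuta-1,3-dien-1-yl]phenyl}-4-oxo-4H-chromene-5,7-diyl diacetate | C=C(C)/C=C/c1cc(-c2coc3cc(OC(C)=O)cc(OC(C)=O)c3c2=O)cc(OC(C)=O)c1OC
F6 | step 5 | 1-(benzyloxy)-3-chloro-5-ethynyl-2-methoxybenzene | C#Cc1cc(Cl)c(OC)c(OCc2ccccc2)c1
F7 | step 5 | (E)-2-{2-[3-(benzyloxy)-5-chloro-4-methoxyphenyl]vinyl}-4,4,5,5-tetramethyl-1,3,2-dioxaborolane | COc1c(Cl)cc(/C=C/B2OC(C)(C)C(C)(C)O2)cc1OCc1ccccc1
F8 | step 2 | 3-(benzyloxy)-5-chloro-4-hydroxybenzaldehyde | O=Cc1cc(Cl)c(O)c(OCc2ccccc2)c1
A1 | alternative 1 | 2,2-dimethyl-5,7-bis(methoxymethoxy)-4H-1,3-benzodioxin-4-one | CC1(C)OC(=O)c2c(OCOC)cc(OCOC)cc2O1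
A2 | alternative 1 | (E)-1-bromo-2-methoxy-3-(methoxymethoxy)-5-(2-methoxyvinyl)benzene | CO/C=C/c1cc(Br)c(OC)c(OCOC)c1
A3 | alternative 1 | 3,5-bis(methoxymethoxy)-6-(oxomethylidene)cyclohexa-2,4-dien-1-one (quinoketene) | O=C=C1C(=O)C=C(OCOC)C=C1OCOC
A4 | alternative 1 | 3-[3-bromo-4-methoxy-5-(methoxymethoxy)phenyl]-5,7-bis(methoxymethoxy)chromen-4-one | O=c1c(-c2cc(Br)c(OC)c(OCOC)c2)coc2cc(OCOC)cc(OCOC)c12
A5 | alternative 2 | (E)-3-[3-bromo-4-methoxy-5-(methoxymethoxy)phenyl]-1-[2-hydroxy-4,6-bis(methoxymethoxy)phenyl]prop-2-en-1-one | COCOc1cc(O)c(C(=O)/C=C/c2cc(Br)c(OC)c(OCOC)c2)c(OCOC)c1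
A6 | alternative 2 | 2-[3-bromo-4-methoxy-5-(methoxymethoxy)phenyl]-1-[2-hydroxy-4,6-bis(methoxymethoxy)phenyl]-3,3-dimethoxypropan-1-one (racemic) | COCOc1cc(O)c(C(=O)C(C(OC)OC)c2cc(Br)c(OC)c(OCOC)c2)c(OCOC)c1
A7 | alternative 2 | 3-(3-bromo-5-hydroxy-4-methoxyphenyl)-5,7-dihydroxychromen-4-one | O=c1c(-c2cc(Br)c(OC)c(O)c2)coc2cc(O)cc(O)c12
A8 | alternative 3 | 3,5-bis(benzyloxy)-2-(trimethylsilyl)phenyl trifluoromethanesulfonate | C[Si](C)(C)c1c(OCc2ccccc2)cc(OCc2ccccc2)cc1OS(=O)(=O)C(F)(F)F
A9 | alternative 3 | 3,5-bis(benzyloxy)benzyne | C1#CC(OCc2ccccc2)=CC(OCc2ccccc2)=C1
A10 | alternative 3 | methyl 2-[3-(benzyloxy)-5-bromo-4-methoxyphenyl]-3-oxopropanoate | COC(=O)C(C=O)c1cc(Br)c(OC)c(OCc2ccccc2)c1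
A11 | alternative 3 | 5,7-bis(benzyloxy)-3-[3-(benzyloxy)-5-bromo-4-methoxyphenyl]chromen-4-one | O=c1c(-c2cc(Br)c(OC)c(OCc3ccccc3)c2)coc2cc(OCc3ccccc3)cc(OCc3ccccc3)c12
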